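**Plan**
- Retrosynthetic cuts, in order: the enol ester O–acyl bond (senecioyl group), the C2' carbonyl oxygen (back to a CH2), the pyranone ring (lactone C2–O1 and C3=C4), the C4–C4a bond (a formyl group), and last the pair C8a–O1 / C8–C1'.
- Enabling feature: O1–C8a and the C8–C1' ketone sit on adjacent carbons of the benzene ring, with the C7 methoxy group on the other side of C8. This is the footprint of a carboxylic acid added across 3-methoxybenzyne.
- Forward: the benzene ring is bought as an aryne precursor. Step 1 installs oxygen and acyl together, step 2 adds the formyl carbon, step 3 closes the pyranone (the only ring closure), and steps 4–5 finish the side chain.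
- Stereochemistry: the target has no stereocentre. C3=C4 is cis by ring constraint and the enol ester alkene ends in two identical methyl groups.

Key step: step 1

Assumption: silyl triflate 1 is treated as a catalogue aryne precursor; if it had to be made, it derives from 3-methoxyphenol by a standard directed silylation/triflation sequence.

Step 1
Reactants: 1 3-methoxy-2-(trimethylsilyl)phenyl trifluoromethanesulfonate (1.5 equiv); 2 3-methylbutanoic acid
Product: 5 1-(2-hydroxy-6-methoxyphenyl)-3-methylbutan-1-one, via 3-methoxybenzyne 3 (not isolated), via ortho-cesiated aryl ester 4 (not isolated)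
Conditions: CsF (4 equiv), THF, 125 °C, sealed tube; aq. NH4Cl work-up
Reagents that add atoms: none
Why: Fluoride removes the silyl group of 1 and triflate departs to give 3-methoxybenzyne 3; cesium 3-methylbutanoate adds through oxygen at the aryne carbon remote from OMe, which places the aryl anion of 4 on the carbon flanked by the new ester oxygen and the methoxy group. In hot aprotic THF this anion attacks its own ester carbonyl (4-exo-trig) to a four-membered alkoxide that opens to the ketone phenoxide, a net insertion of the aryne into the acyl–oxygen bond. The closest known reaction type is the fluoride-triggered insertion of arynes into the C–O bond of carboxylic acids, aliphatic ones included, which gives ortho-hydroxyaryl ketones. No ring remains in the product and no stereocentre is formed. The regioselectivity needed is secured by the substrate: the inductively withdrawing methoxy group, and the distortion it imposes on the aryne, direct the oxygen nucleophile to the distal carbon so that charge develops next to OMe. Acyl transfer must outrun protonation of 4, which is favoured by the high temperature, the absence of other proton sources and excess CsF, which binds HF as CsHF2.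

Step 2
Reactants: 5 1-(2-hydroxy-6-methoxyphenyl)-3-methylbutan-1-one
Product: 7 2-hydroxy-4-methoxy-3-(3-methylbutanoyl)benzaldehyde, via hydroxymethyl phenol 6 (not isolated)
Conditions: MgCl2 (anhydrous), Et3N, (CH2O)n, MeCN, reflux; then 1 M HCl
Reagents that add atoms: paraformaldehyde (reacts as formaldehyde), C=O
Why: Magnesium-mediated ortho-formylation (Casiraghi–Skattebøl reaction): the chloromagnesium phenoxide of 5 (ArOMgCl) delivers coordinated formaldehyde through a six-membered transition state to the only free ortho carbon, which is also para to OMe, and the salicyl alkoxide 6 is then oxidised to the aldehyde by hydride transfer to a second formaldehyde.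

Step 3
Reactants: 7 2-hydroxy-4-methoxy-3-(3-methylbutanoyl)benzaldehyde; 8 ethyl (triphenylphosphoranylidene)acetate
Product: 11 7-methoxy-8-(3-methylbutanoyl)-2H-chromen-2-one, via E-cinnamate ester 9 (not isolated), via Z-cinnamate ester 10 (not isolated)
Conditions: PhNEt2, reflux (about 215 °C), N2
Reagents that add atoms: none
Why: Wittig olefination with the stabilised ylide engages only the aldehyde (the ketone, flanked by two ortho substituents, is inert to it), and at the boiling point of PhNEt2 the E ester 9 equilibrates with the Z ester 10, whose phenol closes the lactone by 6-exo-trig acyl substitution with loss of ethanol.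

Step 4
Reactants: 11 7-methoxy-8-(3-methylbutanoyl)-2H-chromen-2-one
Product: 12 1-(7-methoxy-2-oxo-2H-chromen-8-yl)-3-methylbutane-1,2-dione
Conditions: SeO2 (1.1–1.2 equiv), 1,4-dioxane/H2O, reflux
Reagents that add atoms: selenium dioxide, O=[Se]=O
Why: Riley oxidation: SeO2 reacts with the enol of the aryl ketone at its only α-methylene (ene reaction, [2,3]-shift, loss of selenium and water) to give the 1,2-diketone, while the coumarin has no allylic C–H and the lactone and aryl ether are inert to the reagent.

Step 5
Reactants: 12 1-(7-methoxy-2-oxo-2H-chromen-8-yl)-3-methylbutane-1,2-dione; 13 3-methylbut-2-enoyl chloride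
Product: 15 kimcuongin [1-(7-methoxy-2-oxo-2H-chromen-8-yl)-3-methyl-1-oxobut-2-en-2-yl 3-methylbut-2-enoate], via potassium enolate 14 (not isolated)
Conditions: 12 added to KN(SiMe3)2 (1.05 equiv), THF, −78 °C; then cannulated into 13 (1.5 equiv), THF, −78 → 0 °C
Reagents that add atoms: none
Why: Enolate O-acylation: the isopropyl methine is the only acidic C–H of 12, so KN(SiMe3)2 gives a single tetrasubstituted potassium enolate 14, which an acid chloride should acylate on oxygen because C-acylation would have to build a quaternary carbon, and inverse addition without amine base keeps the senecioyl chloride from forming a vinylketene and a deconjugated ester.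

**Compound list**
1 | 3-methoxy-2-(trimethylsilyl)phenyl trifluoromethanesulfonate | COc1cccc(OS(=O)(=O)C(F)(F)F)c1[Si](C)(C)C | starting material
2 | 3-methylbutanoic acid | CC(C)CC(=O)O | starting material
3 | 3-methoxybenzyne (1-methoxycyclohexa-1,3-dien-5-yne; not isolated) | COC1=CC=CC#C1 | intermediate
4 | [2-methoxy-6-(3-methylbutanoyloxy)phenyl]cesium (ortho-cesiated aryl ester; not isolated) | COc1cccc(OC(=O)CC(C)C)c1[Cs] | intermediate
5 | 1-(2-hydroxy-6-methoxyphenyl)-3-methylbutan-1-one | COc1cccc(O)c1C(=O)CC(C)C | intermediate
6 | 1-[2-hydroxy-3-(hydroxymethyl)-6-methoxyphenyl]-3-methylbutan-1-one (present as its magnesium alkoxide; not isolated) | COc1ccc(CO)c(O)c1C(=O)CC(C)C | intermediate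
7 | 2-hydroxy-4-methoxy-3-(3-methylbutanoyl)benzaldehyde | COc1ccc(C=O)c(O)c1C(=O)CC(C)C | intermediate
8 | ethyl (triphenylphosphoranylidene)acetate | CCOC(=O)C=P(c1ccccc1)(c1ccccc1)c1ccccc1 | starting material
9 | ethyl (E)-3-[2-hydroxy-4-methoxy-3-(3-methylbutanoyl)phenyl]prop-2-enoate (not isolated) | CCOC(=O)/C=C/c1ccc(OC)c(C(=O)CC(C)C)c1O | intermediate
10 | ethyl (Z)-3-[2-hydroxy-4-methoxy-3-(3-methylbutanoyl)phenyl]prop-2-enoate (not isolated) | CCOC(=O)/C=C\c1ccc(OC)c(C(=O)CC(C)C)c1O | intermediate
11 | 7-methoxy-8-(3-methylbutanoyl)-2H-chromen-2-one | COc1ccc2ccc(=O)oc2c1C(=O)CC(C)C | intermediate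
12 | 1-(7-methoxy-2-oxo-2H-chromen-8-yl)-3-methylbutane-1,2-dione | COc1ccc2ccc(=O)oc2c1C(=O)C(=O)C(C)C | intermediate
13 | 3-methylbut-2-enoyl chloride | CC(C)=CC(=O)Cl | starting material
14 | potassium 1-(7-methoxy-2-oxo-2H-chromen-8-yl)-3-methyl-1-oxobut-2-en-2-olate (not isolated) | [K+].COc1ccc2ccc(=O)oc2c1C(=O)C([O-])=C(C)C | intermediate
15 | kimcuongin, 1-(7-methoxy-2-oxo-2H-chromen-8-yl)-3-methyl-1-oxobut-2-en-2-yl 3-methylbut-2-enoate | COc1ccc2ccc(=O)oc2c1C(=O)C(OC(=O)C=C(C)C)=C(C)C | target

**Total step count:** 5. **Longest linear sequence:** 5 steps (1 + 2 → 5 → 7 → 11 → 12 → 15).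

**Steps most likely to fail**

Step 4 (Riley oxidation). The twisted, doubly ortho-substituted aryl ketone may enolise slowly, and once the dione is formed its newly activated isopropyl methine may be oxidised further (hydroxylation or dehydrogenation), so conversion and selectivity could both suffer. The fallback sets out from 11 and avoids selenium. Acid-mediated α-nitrosation (isoamyl nitrite, dry HCl, THF/Et2O, 0 °C to rt) should convert the methylene into the oxime 2-(hydroxyimino)-1-(7-methoxy-2-oxo-2H-chromen-8-yl)-3-methylbutan-1-one F1. Exchange deoximation with aqueous formaldehyde and HCl in THF should then release the diketone, and the route is rejoined at 12.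

Step 1 (aryne insertion). The aryl anion may be protonated, by HF or by the α-methylene of its own ester, before it transfers the acyl group, so that only O-arylation results; partial loss of regiocontrol in the addition is a second possibility. The fallback sets out from 2 and forms the C8–C1' bond by directed ortho-metalation instead. Acid 2 is converted (carbonyldiimidazole, then MeNH(OMe)·HCl) into the Weinreb amide N-methoxy-N,3-dimethylbutanamide F2. Commercial 1,3-dimethoxybenzene is lithiated between its two oxygens (n-BuLi, THF, 0 °C) to (2,6-dimethoxyphenyl)lithium F3, which adds to F2 to give 1-(2,6-dimethoxyphenyl)-3-methylbutan-1-one F4. Chelation-controlled mono-demethylation with BCl3 (CH2Cl2, −78 → 0 °C) should stop after one ether, and the route is rejoined at 5.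

Step 2 (ortho-formylation). Magnesium chelation of the ketone with Et3N present may trigger soft enolisation and aldol addition to formaldehyde at the α-methylene, and the acyl-deactivated, chelated phenoxide may formylate slowly. The fallback sets out from 5 and bypasses the aldehyde 7. Hydroarylation of ethyl propiolate catalysed by Pd(OAc)2 (electrophilic divalent palladium) in CF3CO2H/CH2Cl2 at room temperature should attack the same ortho carbon (para to OMe) and give the Z ester 10 by trans-addition. This lactonises in the acidic medium, and the route is rejoined at 11.

**Further compounds**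
F1 | step 4 | 2-(hydroxyimino)-1-(7-methoxy-2-oxo-2H-chromen-8-yl)-3-methylbutan-1-one (E/Z mixture) | COc1ccc2ccc(=O)oc2c1C(=O)C(=NO)C(C)C
F2 | step 1 | N-methoxy-N,3-dimethylbutanamide | CC(C)CC(=O)N(C)OC
F3 | step 1 | (2,6-dimethoxyphenyl)lithium | [Li]c1c(OC)cccc1OC
F4 | step 1 | 1-(2,6-dimethoxyphenyl)-3-methylbutan-1-one | COc1cccc(OC)c1C(=O)CC(C)C
F0 | step 2 | none | none
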